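**Retrosynthetic overview**

1. The only ring to be made is the γ-butyrolactone (O1, C2 carbonyl, C3, C4, C5); both arenes are bought. The last operations are equilibration of C3 to the trans isomer and replacement of a C3–Cl and a C5–S(p-tolyl) bond by C–H.
2. Key disconnection: O1–C5 and C3–C4 are formed together from an (R)-(Z)-alkenyl p-tolyl sulfoxide (C4=C5 unit carrying the trimethoxybenzyl group) and chloro(3,4-dimethoxybenzyl)ketene (C2–C3 unit). The sequence is O-acylation, [3,3]-sigmatropic shift and lactonisation, with sulfur-to-carbon chirality transfer to C4.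
3. Enabling feature: in the lactone ring C5 is an oxygen-bearing carbon directly bonded to the β-stereocentre C4, and C2 is a carboxyl carbon. C4–C5 can therefore be the two alkene carbons of a vinyl sulfoxide (C5 passing through the aldehyde level as a thionium ion) and O1–C2–C3 a ketene, so that the six atoms C3=C2–O–S–C5=C4 form the array for the sigmatropic shift.
4. The sulfoxide comes from 3,4,5-trimethoxybenzyl chloride, ethynylmagnesium bromide and menthyl p-toluenesulfinate (Andersen synthesis, then Z-selective semihydrogenation).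
5. The ketene precursor comes from 3,4-dimethoxy-L-phenylalanine (chlorodeamination, acid chloride).

Key step: step 6

Assumption: the configuration at the chlorine-bearing carbon of the ketene precursor and of the first lactone is without consequence, because it is erased at the ketene stage and again on dechlorination; it is drawn as formed or left undefined.

**Route**

Step 1
Reactants: 1 3,4,5-trimethoxybenzyl chloride; 2 ethynylmagnesium bromide
Product: 3 1,2,3-trimethoxy-5-(prop-2-yn-1-yl)benzene
Conditions: 2 (3 equiv, 0.5 M in THF), CuCl (cat.), THF, 50 °C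
Reagents that add atoms: none
Why: Copper-catalysed Kumada-type sp3–sp cross-coupling of a benzylic chloride with an alkynyl Grignard reagent, in which the excess of 2 should suppress a second benzylation of the product alkyne and the mild temperature should limit propargyl–allenyl isomerisation.

Step 2
Reactants: 3 1,2,3-trimethoxy-5-(prop-2-yn-1-yl)benzene; 4 (1R,2S,5R)-(−)-menthyl (S)-p-toluenesulfinate
Product: 6 (S)-1,2,3-trimethoxy-5-[3-(p-tolylsulfinyl)prop-2-yn-1-yl]benzene, via alkynylmagnesium bromide 5 (not isolated)
Conditions: EtMgBr, THF, 0 °C → rt; then added to 4, toluene, −20 °C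
Reagents that add atoms: none
Why: Andersen sulfoxide synthesis, in which the alkynyl Grignard reagent 5 displaces mentholate from the diastereomerically pure sulfinate with inversion at sulfur, so the sulfur stereocentre of 6 is set by 4 (the descriptor remains S only because alkynyl outranks p-tolyl).

Step 3
Reactants: 6 (S)-1,2,3-trimethoxy-5-[3-(p-tolylsulfinyl)prop-2-yn-1-yl]benzene
Product: 7 (R,Z)-1,2,3-trimethoxy-5-[3-(p-tolylsulfinyl)prop-2-en-1-yl]benzene
Conditions: H2 (1 atm), RhCl(PPh3)3 (cat.), benzene, rt
Reagents that add atoms: none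
Why: Homogeneous catalytic syn-semihydrogenation of an alkynyl sulfoxide delivers both hydrogens to one side of the triple bond and should stop at the electron-poor Z-alkenyl sulfoxide; sulfur is untouched and its descriptor changes from S to R only because p-tolyl outranks alkenyl.

Step 4
Reactants: 8 3,4-dimethoxy-L-phenylalanine
Product: 9 (S)-2-chloro-3-(3,4-dimethoxyphenyl)propanoic acid
Conditions: NaNO2, 6 M HCl, 0 °C → rt
Reagents that add atoms: hydrogen chloride (as 6 M hydrochloric acid), Cl
Why: Diazotisation and chlorodeamination of an α-amino acid, which should proceed with net retention by double inversion under participation of the neighbouring carboxylate, the configuration of this centre being of no consequence later.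

Step 5
Reactants: 9 (S)-2-chloro-3-(3,4-dimethoxyphenyl)propanoic acid
Product: 10 (S)-2-chloro-3-(3,4-dimethoxyphenyl)propanoyl chloride
Conditions: (COCl)2, DMF (cat.), CH2Cl2, 0 °C → rt; used crude
Reagents that add atoms: oxalyl chloride, O=C(Cl)C(Cl)=O
Why: Acid chloride formation by nucleophilic acyl substitution under chloroiminium catalysis, neutral enough to leave the α-chloride and the dimethoxyarene untouched.

Step 6
Reactants: 7 (R,Z)-1,2,3-trimethoxy-5-[3-(p-tolylsulfinyl)prop-2-en-1-yl]benzene; 10 (S)-2-chloro-3-(3,4-dimethoxyphenyl)propanoyl chloride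
Product: 14 (4S,5R)-3-chloro-3-(3,4-dimethoxybenzyl)-5-(p-tolylthio)-4-(3,4,5-trimethoxybenzyl)dihydrofuran-2(3H)-one (epimer mixture at C-3), via chloro(3,4-dimethoxybenzyl)ketene 11 (not isolated), via acyloxysulfonium enolate 12 (not isolated), via thionium carboxylate 13 (not isolated)
Conditions: 7, Et3N (2.5 equiv), CH2Cl2, −40 °C; 10 (2 equiv) added over 2 h; then → 0 °C
Reagents that add atoms: none
Why: Proposed new method: Et3N should convert 10 into the alkyl(chloro)ketene 11, which the nucleophilic sulfoxide oxygen of 7 attacks at the carbonyl carbon to give the acyloxysulfonium enolate 12; a charge-accelerated [3,3]-sigmatropic shift through the six-atom array C3=C2–O–S–C5=C4 then breaks the weak S–O bond, forms the C3–C4 bond and leaves the thionium carboxylate 13, which is captured at once by its own carboxylate to form the O1–C5 bond. The closest known reaction type is the Marino lactonisation of alkenyl sulfoxides with dichloroketene or chloroketene; what is new is a ketene bearing one chlorine and one benzylic alkyl group, which should stay electrophilic enough because of the chlorine, and the acyloxysulfonium salt that 10 could form directly with 7 would be deprotonated by Et3N to the same enolate 12. The lactone ring is closed in the last event by 5-exo-trig attack of the carboxylate oxygen on the C5=S thionium bond, the sigmatropic step itself closing no ring. C4 is controlled by the sulfur stereocentre: allylic 1,3-strain in the Z-alkenyl sulfonium keeps the sulfur lone pair eclipsed with the alkene and the p-tolyl group pseudo-equatorial in the chair-like transition state, so carbon is delivered only to the alkene face that carries the S–O bond, which for (R)-sulfur and Z geometry gives the C4 configuration of the target; C5 follows from suprafacial addition across the former alkene (arylthio cis to the C4 substituent) and C3 is not controlled, both being erased later. The step needs O-acylation of the sulfoxide to outrun ketene dimerisation and needs the tertiary α-chloro lactone to survive the amine without loss of HCl, which slow addition of 10, low temperature and the high oxygen nucleophilicity of the sulfoxide should secure.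

Step 7
Reactants: 14 (4S,5R)-3-chloro-3-(3,4-dimethoxybenzyl)-5-(p-tolylthio)-4-(3,4,5-trimethoxybenzyl)dihydrofuran-2(3H)-one
Product: 15 (4R)-3-(3,4-dimethoxybenzyl)-4-(3,4,5-trimethoxybenzyl)dihydrofuran-2(3H)-one (mixture of C-3 epimers)
Conditions: Raney Ni (W-2, excess), NaOAc, EtOH, rt → 50 °C
Reagents that add atoms: none
Why: Raney nickel hydrogenolysis (reductive desulfurisation together with hydrodechlorination of the activated tertiary α-chloro lactone) should replace the C5–S and C3–Cl bonds by C–H without touching C4, whose descriptor changes from S to R by priority only, while C3 is left as an epimer mixture.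

Step 8
Reactants: 15 (4R)-3-(3,4-dimethoxybenzyl)-4-(3,4,5-trimethoxybenzyl)dihydrofuran-2(3H)-one (mixture of C-3 epimers)
Product: 16 (3R,4R)-3-(3,4-dimethoxybenzyl)-4-(3,4,5-trimethoxybenzyl)dihydrofuran-2(3H)-one
Conditions: DBU (0.3 equiv), toluene, 80 °C
Reagents that add atoms: none
Why: Base-mediated epimerisation through the lactone enolate equilibrates C3 only, and since the trans-3,4-dibenzyl arrangement is the thermodynamically preferred one for such lactones the mixture should converge on the (3R,4R) isomer under control of the fixed C4 centre.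

**Compound list**

1 | 3,4,5-trimethoxybenzyl chloride | COc1cc(CCl)cc(OC)c1OC | starting material
2 | ethynylmagnesium bromide | C#C[Mg]Br | starting material
3 | 1,2,3-trimethoxy-5-(prop-2-yn-1-yl)benzene | C#CCc1cc(OC)c(OC)c(OC)c1 | intermediate
4 | (1R,2S,5R)-(−)-menthyl (S)-p-toluenesulfinate | CC(C)[C@@H]1CC[C@@H](C)C[C@H]1O[S@](=O)c1ccc(C)cc1 | starting material
5 | [3-(3,4,5-trimethoxyphenyl)prop-1-yn-1-yl]magnesium bromide | Br[Mg]C#CCc1cc(OC)c(OC)c(OC)c1 | intermediate
6 | (S)-1,2,3-trimethoxy-5-[3-(p-tolylsulfinyl)prop-2-yn-1-yl]benzene | Cc1ccc(cc1)[S@](=O)C#CCc1cc(OC)c(OC)c(OC)c1 | intermediate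
7 | (R,Z)-1,2,3-trimethoxy-5-[3-(p-tolylsulfinyl)prop-2-en-1-yl]benzene | Cc1ccc(cc1)[S@](=O)/C=C\Cc1cc(OC)c(OC)c(OC)c1 | intermediate
8 | 3,4-dimethoxy-L-phenylalanine | N[C@@H](Cc1ccc(OC)c(OC)c1)C(=O)O | starting material
9 | (S)-2-chloro-3-(3,4-dimethoxyphenyl)propanoic acid | Cl[C@@H](Cc1ccc(OC)c(OC)c1)C(=O)O | intermediate
10 | (S)-2-chloro-3-(3,4-dimethoxyphenyl)propanoyl chloride | Cl[C@@H](Cc1ccc(OC)c(OC)c1)C(Cl)=O | intermediate
11 | chloro(3,4-dimethoxybenzyl)ketene | O=C=C(Cl)Cc1ccc(OC)c(OC)c1 | intermediate
12 | (R at sulfur) acyloxysulfonium enolate from 7 and 11 (zwitterion; enolate geometry undefined) | [O-]C(=C(Cl)Cc1ccc(OC)c(OC)c1)O[S@@+](c1ccc(C)cc1)/C=C\Cc1cc(OC)c(OC)c(OC)c1 | intermediate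
13 | (3S)-2-chloro-2-(3,4-dimethoxybenzyl)-4-(p-tolylsulfaniumylidene)-3-(3,4,5-trimethoxybenzyl)butanoate (zwitterion; C-2 undefined) | [O-]C(=O)C(Cl)(Cc1ccc(OC)c(OC)c1)[C@@H](Cc1cc(OC)c(OC)c(OC)c1)C=[S+]c1ccc(C)cc1 | intermediate
14 | (4S,5R)-3-chloro-3-(3,4-dimethoxybenzyl)-5-(p-tolylthio)-4-(3,4,5-trimethoxybenzyl)dihydrofuran-2(3H)-one (C-3 epimers; 4,5-cis) | O=C1O[C@H](Sc2ccc(C)cc2)[C@H](Cc2cc(OC)c(OC)c(OC)c2)C1(Cl)Cc1ccc(OC)c(OC)c1 | intermediate
15 | (4R)-3-(3,4-dimethoxybenzyl)-4-(3,4,5-trimethoxybenzyl)dihydrofuran-2(3H)-one (C-3 epimers) | O=C1OC[C@H](Cc2cc(OC)c(OC)c(OC)c2)C1Cc1ccc(OC)c(OC)c1 | intermediate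
16 | (3R,4R)-3-(3,4-dimethoxybenzyl)-4-(3,4,5-trimethoxybenzyl)dihydrofuran-2(3H)-one | COc1ccc(C[C@H]2C(=O)OC[C@@H]2Cc2cc(OC)c(OC)c(OC)c2)cc1OC | target

**Step count and risks**

Total step count: 8. Longest linear sequence: 6 steps (steps 1, 2, 3, 6, 7, 8).

Steps most likely to fail:

Step 6 (proposed new method). The alkyl(chloro)ketene may be acylated too slowly by the sulfoxide, so that ketene dimerisation, direct Pummerer-type consumption of the sulfoxide by the acid chloride, or base-induced loss of HCl from the product takes over. The fallback uses the established dichloroketene version and sets out from 7. Treatment of 7 with trichloroacetyl chloride and Zn–Cu couple in Et2O at reflux should give (4S,5R)-3,3-dichloro-5-(p-tolylthio)-4-(3,4,5-trimethoxybenzyl)dihydrofuran-2(3H)-one F1 with the same chirality transfer. Raney Ni (W-2) with NaOAc in EtOH should then remove both chlorines and the arylthio group to give (R)-4-(3,4,5-trimethoxybenzyl)dihydrofuran-2(3H)-one F2. Deprotonation with LiN(SiMe3)2 in THF at −78 °C and alkylation with 3,4-dimethoxybenzyl bromide, which enters anti to the C4 substituent, comes back to the route at 16; steps 4, 5, 7 and 8 are then not needed.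

Step 7. Hydrogenolysis of the tertiary C–Cl bond may stay incomplete, or HCl may be lost on the basic nickel surface to a butenolide, which would erase C4. The fallback sets out from 14 and separates the two reductions. Zn dust in AcOH at rt (two-electron reduction and protonation of the zinc enolate) should give (4R,5R)-3-(3,4-dimethoxybenzyl)-5-(p-tolylthio)-4-(3,4,5-trimethoxybenzyl)dihydrofuran-2(3H)-one F3 as C-3 epimers under acidic, non-eliminating conditions. Radical-chain cleavage of the C5–S bond with Bu3SnH and AIBN in toluene at reflux then comes back to the route at 15.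

Step 3. Over-reduction, migration of the skipped alkene into conjugation with the arene, or stalling of the rhodium catalyst by sulfur coordination may erode the Z-alkene. The fallback sets out from 3 and uses the opposite alkene geometry together with the opposite sulfur configuration, which should lead to the same C4 configuration. The Grignard reagent 5 and purchased (1S,2R,5S)-(+)-menthyl (R)-p-toluenesulfinate should give (R)-1,2,3-trimethoxy-5-[3-(p-tolylsulfinyl)prop-2-yn-1-yl]benzene F4. Anti-hydroalumination with i-Bu2AlH (or LiAlH4) in THF at −78 °C should give (S,E)-1,2,3-trimethoxy-5-[3-(p-tolylsulfinyl)prop-2-en-1-yl]benzene F5. The conditions of step 6 with 10 should then give (4S,5S)-3-chloro-3-(3,4-dimethoxybenzyl)-5-(p-tolylthio)-4-(3,4,5-trimethoxybenzyl)dihydrofuran-2(3H)-one F6, the 4,5-trans C-5 epimer of 14, and the conditions of step 7 come back to the route at 15.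

**Further compounds**

F1 | step 6 | (4S,5R)-3,3-dichloro-5-(p-tolylthio)-4-(3,4,5-trimethoxybenzyl)dihydrofuran-2(3H)-one | O=C1O[C@H](Sc2ccc(C)cc2)[C@H](Cc2cc(OC)c(OC)c(OC)c2)C1(Cl)Cl
F2 | step 6 | (R)-4-(3,4,5-trimethoxybenzyl)dihydrofuran-2(3H)-one | O=C1OC[C@H](Cc2cc(OC)c(OC)c(OC)c2)C1
F3 | step 7 | (4R,5R)-3-(3,4-dimethoxybenzyl)-5-(p-tolylthio)-4-(3,4,5-trimethoxybenzyl)dihydrofuran-2(3H)-one (C-3 epimers) | O=C1O[C@H](Sc2ccc(C)cc2)[C@H](Cc2cc(OC)c(OC)c(OC)c2)C1Cc1ccc(OC)c(OC)c1
F4 | step 3 | (R)-1,2,3-trimethoxy-5-[3-(p-tolylsulfinyl)prop-2-yn-1-yl]benzene | Cc1ccc(cc1)[S@@](=O)C#CCc1cc(OC)c(OC)c(OC)c1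
F5 | step 3 | (S,E)-1,2,3-trimethoxy-5-[3-(p-tolylsulfinyl)prop-2-en-1-yl]benzene | Cc1ccc(cc1)[S@@](=O)/C=C/Cc1cc(OC)c(OC)c(OC)c1
F6 | step 3 | (4S,5S)-3-chloro-3-(3,4-dimethoxybenzyl)-5-(p-tolylthio)-4-(3,4,5-trimethoxybenzyl)dihydrofuran-2(3H)-one (C-3 epimers) | O=C1O[C@@H](Sc2ccc(C)cc2)[C@H](Cc2cc(OC)c(OC)c(OC)c2)C1(Cl)Cc1ccc(OC)c(OC)c1
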